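If product depends on the catalyst charged multiplied by the minutes it has been working, both earlier runs lie on one scale and the new flasks can be read from it.

| flask | starting material | reagent | precatalyst | remark | time |
|---|---|---|---|---|---|
| alpha | 0.80 M | 0.88 M | 4.2 mM | run made earlier |  |
| theta | 0.80 M | 0.88 M | 23 mM | run made earlier |  |
| south-west | 0.80 M | 0.880 M | 6.0 mM |  | 80 min |
| east | 0.80 M | 0.880 M | 26 mM |  | 80 min |

| alpha: time / min | alpha: product / % | theta: time / min | theta: product / % |
|---|---|---|---|
| 6.00 | 3.9 | 20.0 | 74.0 |
| 15.0 | 14.0 | 40.0 | 99.8 |
| 30.0 | 31.8 | 60.0 | 99.6 |
| 80.0 | 72.7 | 80.0 | 99.6 |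

(each reading ± 0.3 percentage points)

- which one finishes higher in amount of product, in percent of the starting material charged ("neither" within 2 percentage points) (south-west / east / neither)
- amount of product at the end, in percent of the starting material charged, south-west
- amount of product at the end, in percent of the starting material charged, east

Our measure is the log-ratio: the natural logarithm of the starting material charged over the part not yet product. Under a first-order loss it rises in a straight line. In the alpha run it goes from 0.383 at 30.0 min to 1.30 at 80.0 min, a slope of 0.0183 min⁻¹. Run backwards, that line reaches zero at 9.10 min, and we assume this lag for every flask here. Dividing the slope by alpha's c(precatalyst) gives a reading of 4.36 M⁻¹ min⁻¹. Carried to south-west, it gives 84.3 %.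

That constant is the weak link, because alpha's last reading is 72.7 % and the estimate for south-west lies higher than that. Theta's first reading, 74.0 % at 20.0 min, gives 5.37 M⁻¹ min⁻¹ with the same lag, more than alpha's. So we take the mean, 4.87 M⁻¹ min⁻¹, as our catalyst constant, an empirical number: the rise of the log-ratio per minute per unit of precatalyst charged. South-west then comes to 87.4 % and east to >99.9 %. We commit to east.

The forecast also says east, with 85.5 % for south-west and 99.6 % for east. Its ground for south-west is “Over about 71 effective minutes this gives about 85%”. Our south-west figure is higher than that.

At 80 min the flasks stand at 87.9 % in south-west and 100 % in east, so east is higher.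

    catalyst intermediate B ⇌ released group + catalyst intermediate C (K = 0.400 M, k = 0.780 s⁻¹)
    starting material + free catalyst → catalyst intermediate A (k = 0.250 M⁻¹ s⁻¹)
    precatalyst → free catalyst (k = 0.00360 s⁻¹)
    catalyst intermediate C ⇌ catalyst intermediate D (K = 2.60, k = 0.660 s⁻¹)
    2 catalyst intermediate B ⇌ resting dimer, settled at all times (K = 110 M⁻¹)
    reagent + catalyst intermediate A → catalyst intermediate B (k = 0.230 M⁻¹ s⁻¹)
    catalyst intermediate D → free catalyst + product (k = 0.150 s⁻¹)

South-west's result, put through the same log-ratio, gives a constant of 4.96 M⁻¹ min⁻¹ against our 4.87 M⁻¹ min⁻¹. That flask still holds 12 % of its starting material at 80.0 min and stands at 100 % at 800 min, so the gap to east at the asked time is not a difference in where the flasks end. The neighbouring flask is east with 6.50 mM of precatalyst. Its log-ratio, reckoned with our constant, is 2.24, which means 89.4 %. It gives 90.8 %, with 8.9 % of its starting material left.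

The readings come from a simulation for an exercise; scatter was added.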